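**Assumption:** The target SMILES has no stereocentres. The only stereo-element is the E enone C=C, which the route sets thermodynamically.

## Retrosynthetic overview
- The E-chalcone C=C is disconnected by Claisen–Schmidt condensation into 2',4'-dihydroxyacetophenone (7) and 5-prenylvanillin (6).
- The prenyl group of 6 comes from the allyl group of 5-allylvanillin (4) by cross-metathesis with 2-methyl-2-butene.
- 4 comes from aromatic Claisen rearrangement of vanillin allyl ether (3), which can only go to C5 because C3 carries OMe.
- 3 comes from O-allylation of vanillin (1).
- No ring is constructed: both aromatic rings are present in commercial starting materials.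

## Forward synthesis

**Step 1**
Reactants: 1 (vanillin) and 2 (allyl bromide)
Product: 3 (4-allyloxy-3-methoxybenzaldehyde)
Conditions: K2CO3, acetone, reflux
Reagents that add atoms: allyl bromide, C=CCBr
Why: Williamson ether synthesis; the phenoxide is alkylated selectively by the SN2-reactive allyl bromide, and the aldehyde is untouched.

**Step 2**
Reactants: 3
Product: 4 (5-allylvanillin, 3-allyl-4-hydroxy-5-methoxybenzaldehyde)
Conditions: neat or N,N-diethylaniline, 200 °C (or NMP, microwave, 200 °C)
Reagents that add atoms: none
Why: Aromatic Claisen [3,3] rearrangement. The para position is blocked by CHO and one ortho position by OMe, so the allyl group migrates to C5 and the ketone tautomerises back to the phenol.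

**Step 3**
Reactants: 4 and 5 (2-methyl-2-butene)
Product: 6 (5-prenylvanillin, 4-hydroxy-3-methoxy-5-(3-methylbut-2-enyl)benzaldehyde)
Conditions: Grubbs II (5 mol%), excess 2-methyl-2-butene, CH2Cl2, 40 °C, sealed tube
Reagents that add atoms: 2-methyl-2-butene, CC=C(C)C (supplies the =CMe2 terminus; propene is lost)
Why: Olefin cross-metathesis. The monosubstituted terminal allyl alkene reacts with the trisubstituted alkene to give the more substituted prenyl alkene. The free phenol and aldehyde are tolerated, and the large excess of 5 suppresses homodimerisation.

**Step 4**
Reactants: 7 (2',4'-dihydroxyacetophenone) and 6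
Product: 8 (target chalcone)
Conditions: KOH (about 4 equiv), EtOH/H2O, rt to 50 °C, 24–48 h; then aqueous HCl to pH 3
Reagents that add atoms: none (HCl only protonates the phenoxides)
Why: Claisen–Schmidt (base-mediated aldol condensation). Dehydration of the β-hydroxy ketone gives the conjugated enone, and the E isomer is strongly favoured thermodynamically. The excess base accounts for the three acidic phenols, and the prenyl alkene is inert to base, so no chroman forms.

## Checks
- **Target match:** Product 8 has the vanillin ring with OMe at C3, the enone at C1, prenyl at C5 and OH at C4. The A ring is 2,4-dihydroxybenzoyl. This matches COc1cc(/C=C/C(=O)c2ccc(O)cc2O)cc(CC=C(C)C)c1O.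
- **Atom bookkeeping:**
  - Step 1: C8H8O3 + C3H5Br gives C11H12O3 plus HBr.
  - Step 2: isomerisation, C11H12O3.
  - Step 3: C11H12O3 + C5H10 gives C13H16O3 plus propene (C3H6).
  - Step 4: C13H16O3 + C8H8O3 gives C21H22O5 plus H2O.
- **Functional group survival:** CHO survives steps 1–3. The prenyl alkene and free phenols survive the basic step 4. No acid stronger than the dilute HCl workup is used, so no chroman cyclisation occurs.
- **Stereochemistry:** The E geometry is set in step 4 and nothing later can change it.

## Compound list
1 | vanillin | COc1cc(C=O)ccc1O | starting material
2 | allyl bromide | C=CCBr | starting material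
3 | 4-allyloxy-3-methoxybenzaldehyde | COc1cc(C=O)ccc1OCC=C | intermediate
4 | 5-allylvanillin | COc1cc(C=O)cc(CC=C)c1O | intermediate
5 | 2-methyl-2-butene | CC=C(C)C | starting material
6 | 5-prenylvanillin | COc1cc(C=O)cc(CC=C(C)C)c1O | intermediate
7 | 2',4'-dihydroxyacetophenone | CC(=O)c1ccc(O)cc1O | starting material
8 | target chalcone (E) | COc1cc(/C=C/C(=O)c2ccc(O)cc2O)cc(CC=C(C)C)c1O | target

## Step count
- Total steps: 4.
- Longest linear sequence: 4 (vanillin → 3 → 4 → 6 → 8).

## Three steps most likely to fail
1. **Step 3 (cross-metathesis).** Ru–H isomerisation of the allyl group to a propenyl group, or incomplete conversion, could lower the yield.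
   - Fallback: change the approach to a coupling route. Use 5-bromovanillin, protect the phenol as MOM and the aldehyde as its dimethyl acetal, then do Br–Li exchange and CuI-catalysed SN2 coupling with prenyl bromide, and finally deprotect.
2. **Step 4 (Claisen–Schmidt on unprotected polyphenols).** The 4-phenoxide of 6 deactivates the aldehyde, so conversion and yield may be low.
   - Fallback: bis-MOM-protect 7 and 6, condense under standard base conditions, then remove the MOM groups with mild acid (e.g. HCl/MeOH, rt).
3. **Step 2 (thermal Claisen).** At 200 °C the aldehyde-bearing aryl allyl ether may decompose or give low conversion.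
   - Fallback: avoid the thermal rearrangement and install the allyl group by Pd-catalysed Suzuki or Stille coupling of 5-iodovanillin with allyltributylstannane or allyl-Bpin. Run the cross-metathesis on the resulting 5-allylvanillin as in step 3.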